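## Structural features

Compound 27 is an achiral, mirror-symmetric array of three hexasubstituted benzene rings: a central butanoylphloroglucinol (ring B) whose C3 and C5 each carry a CH2 bridge to an outer ring (rings A and C). Each outer ring is a 3-butanoyl-2,4-dihydroxy-6-methoxy-5-methylphenyl unit bound through C1'. There are no stereocentres, so the problems are purely constitutional: placing eighteen ring substituents and telling apart nine phenolic oxygens, seven free and two methylated. The two methyl ethers sit at C6', between the C5' methyl and the bridge-bearing C1' and para to the ketone, while every ketone lies between two hydrogen-bonding hydroxyls. Late selective methylation or demethylation among these oxygens would therefore be unreliable. The bis-benzylic CH2 links join electron-rich phenol rings and can be cut or scrambled through quinone methides by strong acid or base, and the free polyphenols are air-sensitive. The key step exploits the pattern of rings A and C: C1'–C6'(OMe)–C5'(Me)–C4'(OH) is a four-carbon diene unit oxygenated twice at one end and once in the middle, and C2'(O)–C3'(acyl) is an alkynyl ketone with an alkoxy group on the far alkyne carbon.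

## Logic of the disconnections

27 to 24 and 25. The bond between C1 of ring B and the butanoyl carbonyl carbon is cut. C1 is the only unsubstituted ring carbon of 24 and lies on a phloroglucinol nucleus, so C-acylation has one possible site. The forward step must acylate carbon without cleaving the CH2 bridges, which points to nitrile/HCl conditions and away from an acid chloride with AlCl3.

24 to 23. Five O–CH2Ph bonds are cut. All oxygens that must end free carry one kind of group, removed by neutral hydrogenolysis that cannot touch the two methyl ethers. For this reason the C2' oxygen carries benzyl and not ethyl. An ethyl ether there would lie beside a ketone already chelated by the C4' hydroxyl, would need a boron or aluminium halide, and would compete with the equally hindered C6' methyl ether. The forward step must leave three aryl ketones intact.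

23 to 15 and two molecules of 21. Four C–C bonds are cut, C1'–C2' and C3'–C4' in each outer ring. Both hexasubstituted outer rings fall back to two open-chain arms on ring B and a six-carbon alkynone. The C6' methoxyl, the free C4' hydroxyl and the protected C2' oxygen are all written into the components. The forward step must be a twofold, regioselective cycloaddition–aromatisation at or below 40 °C.

21 to 16, 17 and 18. The acyl–alkynyl bond and the O–C(sp) bond are cut. A lithium alkoxyacetylide made in one flask from 16 and 17 is acylated once by 18. The demand is low temperature throughout, since benzyl alkynyl ethers rearrange on heating.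

15 to 13. Two O–Si bonds are cut and a hydrogen is returned to C4 of each chain. This gives a storable bis(enoate) in place of a moisture-sensitive diene. The forward enolisation must occur at the γ-carbon and give the (2Z) enol ether.

13 to 12. The C3–OMe bonds are cut. The methoxyl that becomes C6'–OMe is introduced where a ketone fixes its position unambiguously.

12 to 8 and two molecules of 5. In each arm the C2–C3 bond and the C2–CH3 bond are cut. The carboxyl carbon of 8 becomes the ketone C3, 5 delivers C1 and C2 as a masked acetate unit, and the C-methyl group is added last at C2, the one doubly activated position of the arm. C1 and C2 become C4' and C5' of the outer rings. This cut is preferred to one at C4–C5 of each arm, which would need a bis(halomethyl) derivative of the tribenzyloxybenzene. Such trialkoxybenzyl halides ionise readily and the ring still has a nucleophilic C–H, so self-condensation would threaten. The forward sequence must stop at one methyl group per arm.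

8 to 4 and two molecules of 5. The Cα–Cβ bond of each propanoic acid arm is cut. The aldehyde carbon of 4 becomes the future bridge CH2. Condensation, reduction and decarboxylation are to run in one pot without a cationic benzylic intermediate.

4 to 3. Three O–benzyl bonds are cut. Benzylation after formylation is chosen because the two aldehyde groups suppress the C-benzylation that troubles direct etherification of 1.

3 to 1. Two aryl–CHO bonds are cut. Compound 1 is nucleophilic enough for double formylation. The third position stays as the C–H that is acylated in the last step.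

## Other disconnections considered

Alternative 1: The cut is the ring B bond between the butanoyl-bearing carbon and a neighbouring C–OH carbon. In the forward sense, base would make C6 of triketo ester A2 attack its ester carbon (Claisen closure) to give A1, the tetra-O-benzyl ether of 27. In its favour, the closure follows the biosynthetic logic of acylphloroglucinols and needs only base. The central butanoyl group arrives with the ring, so no late C-acylation of a bridged polyphenol is needed; on this point it is better than the chosen plan. Against it, A2 carries two bulky arylmethyl groups at C2 and C4 and has several acidic sites. Aldol closure from C2 onto the C7 carbonyl and O-cyclisation to a lactone are expected to compete, and the C2 substituent hinders attack on the ester. Both outer rings would have to be made separately as fully substituted units and attached regioselectively at C2 and C4 of a polyketide chain. Structurally both plans end with one hydrogenolysis and neither meets a stereocentre, so they are equal there. Mechanistically the Claisen folding has closer precedent in type than the chosen cycloaddition. In step economy it is clearly longer, since the chosen plan makes both outer rings in one operation.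

Alternative 2: The cuts are the aryl–carbonyl bond and the neighbouring aryl–oxygen bond of ring B. In the forward sense, fluoride acts on ortho-silyl triflate A4 in the presence of A5 (aryne insertion); the carboxylate oxygen adds next to the benzylic arm and the acyl group shifts to the adjacent carbanion, giving A3. In its favour, the butanoyl group and its flanking hydroxyl are placed in one non-acidic step on a finished skeleton, which is gentler on the CH2 bridges than the final acylation of the chosen plan. The benzyloxy group beside the reactive bond should direct the addition. Against it, A4 is a hexasubstituted silyl triflate that needs a long preparation. The reactive triple bond is flanked on both sides. Simple proton transfer giving the aryl ester instead of acyl migration is the usual competitor with a free acid. The outer-ring ketones and benzylic hydrogens offer further reaction partners. On regiochemical certainty the two plans are equal, since the chosen plan has only one free carbon to acylate. In step economy it is worse, because both outer rings must again be made separately and joined.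

Alternative 3: The cut is the C2'–C3' bond of each outer ring. In the forward sense, base would fold both triketo ester arms of A7 at once, C6 of each chain attacking its ester carbon, to give A6. In its favour, it is two-directional like the chosen plan, so it is equal in convergence. It uses robust reagents with no silyl diene or alkynyl ether, and it allows the central butanoyl group to be installed at the very start; on those two points it is better. Against it, A6 has three free hydroxyls on each outer ring. The C6' methyl ethers would have to be added afterwards by selective mono-methylation, a selectivity problem that the chosen plan avoids by bringing the methoxyl in as an enol ether. Each Claisen closure must also occur at an ester whose α-carbon carries the bridge, in competition with aldol and lactone closures, on two arms independently. A7 itself needs lengthy chain extension through poorly behaved polyketo intermediates. The number of ring-forming events is equal, but the overall count is higher.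

Key step: step 8

Remarks on the chemistry: N-methoxy-N-methylbutanamide 18 is taken to be a catalogue reagent. The alkynone carries a benzyl and not an ethyl group on the ynol oxygen, so that this oxygen is freed in the same hydrogenolysis as the ring B ethers. Compound 12 is expected as a mixture of diastereomers and 13 as a mixture of double-bond isomers; the stereocentres of 12 disappear in step 5 and the double-bond isomerism of 13 in step 6.

## Route

Step 1
Reactants: 1 phloroglucinol (benzene-1,3,5-triol)
Product: 3 2,4,6-trihydroxybenzene-1,3-dicarbaldehyde, via bis(iminium) dichloride 2 (not isolated)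
Conditions: POCl3 (2.4 equiv), DMF (2.4 equiv), 1,4-dioxane, 0 °C → rt; then H2O, rt
Reagents that add atoms: N,N-dimethylformamide, CN(C)C=O; water, O
Why: Vilsmeier–Haack formylation; the free triol is nucleophilic enough to take two chloroiminium units, and the third position is deactivated by them, so stoichiometry should stop the reaction at the dialdehyde.

Step 2
Reactants: 3 2,4,6-trihydroxybenzene-1,3-dicarbaldehyde
Product: 4 2,4,6-tris(benzyloxy)benzene-1,3-dicarbaldehyde
Conditions: BnBr (3.6 equiv), K2CO3 (4 equiv), DMF, 60 °C
Reagents that add atoms: benzyl bromide, BrCc1ccccc1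
Why: Williamson ether synthesis; the two formyl groups lower the nucleophilicity of the ring carbon, so O-benzylation should prevail, and warming overcomes the hydrogen bonds of the hydroxyls to the aldehydes.

Step 3
Reactants: 4 2,4,6-tris(benzyloxy)benzene-1,3-dicarbaldehyde; 5 2,2-dimethyl-1,3-dioxane-4,6-dione (two equivalents)
Product: 8 3,3'-[2,4,6-tris(benzyloxy)-1,3-phenylene]dipropanoic acid, via bis(arylidene) dioxanedione 6 (not isolated), via bis(arylmethyl) dioxanedione 7 (not isolated)
Conditions: 5 (2.4 equiv), HCO2H–Et3N (5:2), 95–100 °C; then aq. HCl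
Reagents that add atoms: none
Why: Knoevenagel condensation, conjugate reduction of the alkylidene by formate and hydrolytic decarboxylation in one pot; each aldehyde gains a CH2CO2H unit without an ionisable trialkoxybenzyl halide, and benzyl ethers are inert to formate without a hydrogenation catalyst.

Step 4
Reactants: 8 3,3'-[2,4,6-tris(benzyloxy)-1,3-phenylene]dipropanoic acid; 5 2,2-dimethyl-1,3-dioxane-4,6-dione (two equivalents)
Product: 12 dimethyl 5,5'-[2,4,6-tris(benzyloxy)-1,3-phenylene]bis(2-methyl-3-oxopentanoate), via bis(acyl imidazole) 9 (not isolated), via bis(acyl dioxanedione) 10 (not isolated), via bis(3-oxo ester) 11 (not isolated)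
Conditions: 1,1'-carbonyldiimidazole (2.2 equiv), CH2Cl2, rt; 5 (2.4 equiv), DMAP (cat.), rt; 1 M HCl wash, evaporate; MeOH, reflux; evaporate; K2CO3 (2.4 equiv), MeI (2.1 equiv), acetone, rt
Reagents that add atoms: methanol, CO; iodomethane, CI
Why: Acyl imidazole 9 C-acylates the dioxanedione, and the acyl dioxanedione loses acetone and CO2 in hot methanol through an acylketene (Oikawa–Yonemitsu 3-oxo ester synthesis); the crude intermediates are carried on without purification. Enolate alkylation with K2CO3 and MeI then places one methyl group on the doubly activated C2 of each arm, and the two epimerisable stereocentres so formed disappear in step 5.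

Step 5
Reactants: 12 dimethyl 5,5'-[2,4,6-tris(benzyloxy)-1,3-phenylene]bis(2-methyl-3-oxopentanoate)
Product: 13 dimethyl (2E,2'E)-5,5'-[2,4,6-tris(benzyloxy)-1,3-phenylene]bis(3-methoxy-2-methylpent-2-enoate)
Conditions: HC(OMe)3 (excess), H2SO4 (cat.), MeOH, rt → 45 °C; NaHCO3
Reagents that add atoms: trimethyl orthoformate, COC(OC)OC
Why: Acid-catalysed enol ether formation with the orthoformate as methyl source and dehydrating agent, the standard conversion of a 2-alkyl-3-oxo ester into its 3-methoxy enoate; the double-bond geometry is immaterial for step 6.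

Step 6
Reactants: 13 dimethyl (2E,2'E)-5,5'-[2,4,6-tris(benzyloxy)-1,3-phenylene]bis(3-methoxy-2-methylpent-2-enoate)
Product: 15 1,3,5-tris(benzyloxy)-2,4-bis[(2Z)-3,5-dimethoxy-4-methyl-5-(trimethylsilyloxy)penta-2,4-dien-1-yl]benzene, via dilithium bis(dienolate) 14 (not isolated)
Conditions: LiN(iPr)2 (2.6 equiv), THF, −78 °C; TMSCl (3 equiv), −78 → 0 °C; evaporate, pentane, filter under Ar; used crude
Reagents that add atoms: chlorotrimethylsilane, C[Si](C)(C)Cl
Why: γ-Deprotonation of a 3-alkoxy enoate (no α-hydrogen is present) and O-silylation of the extended enolate give the vinylketene acetal; allylic strain with the C4 methyl should turn the C1 methylene cis to the C3 methoxyl, giving the (2Z) enol ether.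

Step 7
Reactants: 16 benzyl alcohol; 17 trichloroethene; 18 N-methoxy-N-methylbutanamide
Product: 21 1-(benzyloxy)hex-1-yn-3-one, via benzyl (E)-1,2-dichloroethenyl ether 19 (not isolated), via lithium (benzyloxy)ethynide 20 (not isolated)
Conditions: 16, KH (1.1 equiv), THF, 0 °C; 17, −50 °C → rt; n-BuLi (2.5 equiv), −78 → −40 °C; 18, −78 → −20 °C; cold aq. NH4Cl; chromatography on Et3N-deactivated silica, stored cold
Reagents that add atoms: none
Why: Alkoxide addition–elimination on trichloroethene gives the dichloroethenyl ether, n-BuLi effects dehydrochlorination and chlorine–lithium exchange to the alkoxyacetylide, and the Weinreb ketone synthesis stops at single acylation.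

Step 8
Reactants: 15 1,3,5-tris(benzyloxy)-2,4-bis[(2Z)-3,5-dimethoxy-4-methyl-5-(trimethylsilyloxy)penta-2,4-dien-1-yl]benzene; 21 1-(benzyloxy)hex-1-yn-3-one (two equivalents)
Product: 23 1,3,5-tris(benzyloxy)-2,4-bis{[2-(benzyloxy)-3-butanoyl-4-hydroxy-6-methoxy-5-methylphenyl]methyl}benzene, via bis(cyclohexadiene) cycloadduct 22 (not isolated)
Conditions: 21 (2.6 equiv), PhMe (0.5 M), 0 → 40 °C, Ar; then 1 M HCl, THF, 0 °C → rt
Reagents that add atoms: none
Why: Proposed new method: each vinylketene acetal arm of 15 should bond through its nucleophilic C2 (the CH next to the bridge CH2) to the benzyloxy-bearing carbon of 21, the electrophilic position β to the ketone, while the acyl-bearing alkyne carbon bonds to the ketene acetal carbon, either in one asynchronous [4+2] event or by vinylogous Mukaiyama–Michael addition followed by ring closure. The closest known reaction type is the Diels–Alder reaction of 1,1,3-trioxygenated silyl dienes with acetylenic ketones and esters followed by aromatising loss of alcohol; new here are the donor-substituted ynone, the fully substituted diene and the twofold execution. Each outer ring is closed as a six-membered carbocycle by intermolecular [4+2] cycloaddition that makes C1'–C2' and C3'–C4', giving the cyclohexa-2,5-diene ketal 22. Acid then removes methanol across C1' and C4' of each new ring and cleaves the silyl ether, so the ketene acetal carbon ends as the chelated C4' hydroxyl. No stereocentre is set, because the sp3 carbons of 22 are lost on aromatisation. The step needs head-to-tail regioselectivity, which the polarity match between the diene terminus and the ynone β-carbon should secure, and reaction at C≡C and not at C=O, which the absence of a Lewis acid favours. The (2Z) enol ether keeps the bridge CH2 on the outside of the s-cis diene, and the temperature is limited to 40 °C because benzyl alkynyl ethers can rearrange sigmatropically on stronger heating.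

Step 9
Reactants: 23 1,3,5-tris(benzyloxy)-2,4-bis{[2-(benzyloxy)-3-butanoyl-4-hydroxy-6-methoxy-5-methylphenyl]methyl}benzene
Product: 24 2,4-bis[(3-butanoyl-2,4-dihydroxy-6-methoxy-5-methylphenyl)methyl]benzene-1,3,5-triol
Conditions: H2 (1 atm), 10% Pd/C, EtOAc–MeOH (degassed), rt; filtered under Ar
Reagents that add atoms: none
Why: Catalytic hydrogenolysis of five aryl benzyl ethers; the methyl ethers, the diarylmethane C–C bonds and the hindered, hydrogen-bonded aryl ketones should be untouched at 1 atm and rt.

Step 10
Reactants: 24 2,4-bis[(3-butanoyl-2,4-dihydroxy-6-methoxy-5-methylphenyl)methyl]benzene-1,3,5-triol; 25 butanenitrile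
Product: 27 1-[3,5-bis[(3-butanoyl-2,4-dihydroxy-6-methoxy-5-methylphenyl)methyl]-2,4,6-trihydroxyphenyl]butan-1-one, via ketiminium chloride 26 (not isolated)
Conditions: 25 (3 equiv), ZnCl2 (fused, 1 equiv), HCl (g), Et2O–1,4-dioxane, 0 °C → rt; then H2O, 80 °C
Reagents that add atoms: water, O
Why: Houben–Hoesch acylation; the nitrilium ion can attack only the single unsubstituted carbon, which lies on the phloroglucinol nucleus of ring B, and hydrolysis of the ketiminium salt gives the ketone without O-acylation of the other phenols.

## Compound list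

1 | phloroglucinol (benzene-1,3,5-triol) | Oc1cc(O)cc(O)c1 | starting material
2 | bis(iminium) dichloride of the twofold Vilsmeier adduct | Oc1cc(O)c(C=[N+](C)C)c(O)c1C=[N+](C)C.[Cl-].[Cl-] | intermediate
3 | 2,4,6-trihydroxybenzene-1,3-dicarbaldehyde | O=Cc1c(O)cc(O)c(C=O)c1O | intermediate
4 | 2,4,6-tris(benzyloxy)benzene-1,3-dicarbaldehyde | O=Cc1c(OCc2ccccc2)cc(OCc2ccccc2)c(C=O)c1OCc1ccccc1 | intermediate
5 | 2,2-dimethyl-1,3-dioxane-4,6-dione | CC1(C)OC(=O)CC(=O)O1 | starting material
6 | 5,5'-{[2,4,6-tris(benzyloxy)-1,3-phenylene]dimethanylylidene}bis(2,2-dimethyl-1,3-dioxane-4,6-dione) | CC1(C)OC(=O)C(=Cc2c(OCc3ccccc3)cc(OCc3ccccc3)c(C=C3C(=O)OC(C)(C)OC3=O)c2OCc2ccccc2)C(=O)O1 | intermediate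
7 | 5,5'-{[2,4,6-tris(benzyloxy)-1,3-phenylene]bis(methylene)}bis(2,2-dimethyl-1,3-dioxane-4,6-dione) | CC1(C)OC(=O)C(Cc2c(OCc3ccccc3)cc(OCc3ccccc3)c(CC3C(=O)OC(C)(C)OC3=O)c2OCc2ccccc2)C(=O)O1 | intermediate
8 | 3,3'-[2,4,6-tris(benzyloxy)-1,3-phenylene]dipropanoic acid | OC(=O)CCc1c(OCc2ccccc2)cc(OCc2ccccc2)c(CCC(=O)O)c1OCc1ccccc1 | intermediate
9 | 1,1'-{3,3'-[2,4,6-tris(benzyloxy)-1,3-phenylene]dipropanoyl}bis(1H-imidazole) | O=C(CCc1c(OCc2ccccc2)cc(OCc2ccccc2)c(CCC(=O)n2ccnc2)c1OCc1ccccc1)n1ccnc1 | intermediate
10 | 5,5'-{[2,4,6-tris(benzyloxy)-1,3-phenylene]bis(1-hydroxypropan-3-yl-1-ylidene)}bis(2,2-dimethyl-1,3-dioxane-4,6-dione) (enol form of the twofold acyl dioxanedione) | CC1(C)OC(=O)C(=C(O)CCc2c(OCc3ccccc3)cc(OCc3ccccc3)c(CCC(O)=C3C(=O)OC(C)(C)OC3=O)c2OCc2ccccc2)C(=O)O1 | intermediate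
11 | dimethyl 5,5'-[2,4,6-tris(benzyloxy)-1,3-phenylene]bis(3-oxopentanoate) | COC(=O)CC(=O)CCc1c(OCc2ccccc2)cc(OCc2ccccc2)c(CCC(=O)CC(=O)OC)c1OCc1ccccc1 | intermediate
12 | dimethyl 5,5'-[2,4,6-tris(benzyloxy)-1,3-phenylene]bis(2-methyl-3-oxopentanoate) (mixture of diastereomers) | COC(=O)C(C)C(=O)CCc1c(OCc2ccccc2)cc(OCc2ccccc2)c(CCC(=O)C(C)C(=O)OC)c1OCc1ccccc1 | intermediate
13 | dimethyl (2E,2'E)-5,5'-[2,4,6-tris(benzyloxy)-1,3-phenylene]bis(3-methoxy-2-methylpent-2-enoate) (drawn as the E,E isomer; isomer mixture acceptable) | COC(=O)/C(C)=C(OC)\CCc1c(OCc2ccccc2)cc(OCc2ccccc2)c(CC/C(OC)=C(C)\C(=O)OC)c1OCc1ccccc1 | intermediate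
14 | dilithium bis(dienolate) of 13, (Z) at both new enol ether double bonds | O(Cc1ccccc1)c1cc(OCc2ccccc2)c(C/C=C(\OC)C(C)=C(OC)[O-])c(OCc2ccccc2)c1C/C=C(\OC)C(C)=C(OC)[O-].[Li+].[Li+] | intermediate
15 | 1,3,5-tris(benzyloxy)-2,4-bis[(2Z)-3,5-dimethoxy-4-methyl-5-(trimethylsilyloxy)penta-2,4-dien-1-yl]benzene (ketene acetal geometry immaterial) | O(Cc1ccccc1)c1cc(OCc2ccccc2)c(C/C=C(\OC)C(C)=C(OC)O[Si](C)(C)C)c(OCc2ccccc2)c1C/C=C(\OC)C(C)=C(OC)O[Si](C)(C)C | intermediate
16 | benzyl alcohol | OCc1ccccc1 | starting material
17 | trichloroethene | ClC=C(Cl)Cl | starting material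
18 | N-methoxy-N-methylbutanamide | CCCC(=O)N(C)OC | starting material
19 | benzyl (E)-1,2-dichloroethenyl ether | Cl/C=C(/Cl)OCc1ccccc1 | intermediate
20 | lithium (benzyloxy)ethynide | [Li+].[C-]#COCc1ccccc1 | intermediate
21 | 1-(benzyloxy)hex-1-yn-3-one | CCCC(=O)C#COCc1ccccc1 | intermediate
22 | 1,3,5-tris(benzyloxy)-2,4-bis{[2-(benzyloxy)-3-butanoyl-4,6-dimethoxy-5-methyl-4-(trimethylsilyloxy)cyclohexa-2,5-dien-1-yl]methyl}benzene (mixture of diastereomers) | O(Cc1ccccc1)c1cc(OCc2ccccc2)c(CC2C(OCc3ccccc3)=C(C(=O)CCC)C(OC)(O[Si](C)(C)C)C(C)=C2OC)c(OCc2ccccc2)c1CC1C(OCc2ccccc2)=C(C(=O)CCC)C(OC)(O[Si](C)(C)C)C(C)=C1OC | intermediate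
23 | 1,3,5-tris(benzyloxy)-2,4-bis{[2-(benzyloxy)-3-butanoyl-4-hydroxy-6-methoxy-5-methylphenyl]methyl}benzene | O(Cc1ccccc1)c1cc(OCc2ccccc2)c(Cc2c(OCc3ccccc3)c(C(=O)CCC)c(O)c(C)c2OC)c(OCc2ccccc2)c1Cc1c(OCc2ccccc2)c(C(=O)CCC)c(O)c(C)c1OC | intermediate
24 | 2,4-bis[(3-butanoyl-2,4-dihydroxy-6-methoxy-5-methylphenyl)methyl]benzene-1,3,5-triol | Oc1cc(O)c(Cc2c(O)c(C(=O)CCC)c(O)c(C)c2OC)c(O)c1Cc1c(O)c(C(=O)CCC)c(O)c(C)c1OC | intermediate
25 | butanenitrile | CCCC#N | starting material
26 | ketiminium chloride of 27 (C=NH2+ in place of the ring B ketone) | CCCC(=[NH2+])c1c(O)c(Cc2c(O)c(C(=O)CCC)c(O)c(C)c2OC)c(O)c(Cc2c(O)c(C(=O)CCC)c(O)c(C)c2OC)c1O.[Cl-] | intermediate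
27 | 1-[3,5-bis[(3-butanoyl-2,4-dihydroxy-6-methoxy-5-methylphenyl)methyl]-2,4,6-trihydroxyphenyl]butan-1-one (CNP0264591.0) | CCCC(=O)c1c(O)c(Cc2c(O)c(C(=O)CCC)c(O)c(C)c2OC)c(O)c(Cc2c(O)c(C(=O)CCC)c(O)c(C)c2OC)c1O | target

## Step count and least certain steps

Total: 10 steps. Longest linear sequence: 9 steps (steps 1–6, 8, 9, 10); step 7 is the side branch to 21.

**Step 8 (key step, proposed new method).** The alkoxy donor lowers the dienophilicity of 21, and the diene of 15 is fully substituted. Slow cycloaddition would allow hydrolysis or desilylation of the ketene acetals, sigmatropic decomposition of the benzyl alkynyl ether, stopping after one annulation, or 1,2-addition at the ketone. A first adjustment within the same disconnection would be Lewis-acid or fluoride promotion of the stepwise Michael–ring closure variant.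

The fallback uses known chemistry, sets out from 1 and 25 and returns at 27. The outer rings are made as separate units and joined to ring B by Mannich-base (quinone methide) coupling. Houben–Hoesch reaction of 1 with 25 (ZnCl2, HCl, Et2O; then hot water) gives 1-(2,4,6-trihydroxyphenyl)butan-1-one F1. The same reaction on purchased 2-methylbenzene-1,3,5-triol F2 gives 1-(2,4,6-trihydroxy-3-methylphenyl)butan-1-one F3. Methylation of F3 with one equivalent of dimethyl sulfate and K2CO3 in acetone should occur at the non-chelated hydroxyl para to the ketone and give 1-(2,6-dihydroxy-4-methoxy-3-methylphenyl)butan-1-one F4. Aminomethylation of its single free ring position with formaldehyde and dimethylamine in ethanol gives 1-{3-[(dimethylamino)methyl]-2,6-dihydroxy-4-methoxy-5-methylphenyl}butan-1-one F5. Heating F1 with two equivalents of F5 in 1,4-dioxane should release dimethylamine, form the ortho-quinone methide and alkylate both free positions of F1, giving 27.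

**Step 10.** Ring B of 24 is easily protonated at carbon, so HCl/ZnCl2 may cause loss or migration of an arylmethyl group (retro-Friedel–Crafts) in competition with acylation. Imidate formation at phenols, incomplete ketiminium hydrolysis and air oxidation of the triol are further risks.

The fallback reverses the order, sets out from 23 and returns at 27. Friedel–Crafts acylation of 23 at the ring B C–H with the mixed anhydride of butanoic acid and trifluoroacetic anhydride (CH2Cl2, rt) is followed by brief K2CO3/MeOH to cleave any esters on the C4' hydroxyls. This should give 1-[2,4,6-tris(benzyloxy)-3,5-bis{[2-(benzyloxy)-3-butanoyl-4-hydroxy-6-methoxy-5-methylphenyl]methyl}phenyl]butan-1-one F6. Hydrogenolysis (H2, 10% Pd/C) then gives 27, with no free polyphenol exposed to acid.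

**Step 7.** The benzyl alkynyl ether unit may be lost by [3,3] sigmatropic rearrangement during warming, concentration or chromatography, and the acetylide may add sluggishly to the amide.

The fallback changes the O-substituent and the deprotection chemistry, sets out from 17 and 18 and returns at 24. Propan-2-ol is used in place of 16 under the conditions of step 7, giving 1-(propan-2-yloxy)hex-1-yn-3-one F7, which has no benzylic rearrangement pathway. Cycloaddition of F7 with 15 as in step 8 (heating to about 70 °C is now permissible) should give 1,3,5-tris(benzyloxy)-2,4-bis{[3-butanoyl-4-hydroxy-6-methoxy-5-methyl-2-(propan-2-yloxy)phenyl]methyl}benzene F8. BCl3 with pentamethylbenzene in CH2Cl2 at −78 → 0 °C should cleave the benzyl and isopropyl ethers, which ionise far more readily than methyl ethers, giving 24.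

**Step 3.** Both aldehydes of 4 are flanked by two benzyloxy groups, so condensation may be slow or stop at one arm. Reduction and decarboxylation may also be incomplete, leaving mixtures.

The fallback sets out from 4 and returns at 8. Wittig olefination with methyl (triphenylphosphoranylidene)acetate (PhMe, 100 °C) gives dimethyl (2E,2'E)-3,3'-[2,4,6-tris(benzyloxy)-1,3-phenylene]bis(prop-2-enoate) F9. Homogeneous hydrogenation (H2, RhCl(PPh3)3, benzene–EtOH), which leaves benzyl ethers intact, gives dimethyl 3,3'-[2,4,6-tris(benzyloxy)-1,3-phenylene]dipropanoate F10. Saponification (LiOH, THF–H2O) gives 8.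

**Step 4.** The alkylation of crude 11 may not stop at one methyl group per arm, giving under- and over-methylated arms or O-methylated enol ethers. Incomplete acylation of 5 on one arm would also carry through. A first adjustment would be to purify 11 before the alkylation.

The fallback brings the methyl group in with the nucleophile, sets out from 8 and returns at 12. Compound 8 is converted into 9 as in step 4. Methyl propanoate F11 (purchased) is deprotonated with LiN(iPr)2 in THF at −78 °C to lithium 1-methoxyprop-1-en-1-olate F12, used in excess, and 9 is added at −78 → −30 °C. Crossed Claisen condensation, which consumes two molecules of F12, should give 12 directly with no alkylation.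

## Further compounds

F1 | step 8 | 1-(2,4,6-trihydroxyphenyl)butan-1-one | CCCC(=O)c1c(O)cc(O)cc1O
F2 | step 8 | 2-methylbenzene-1,3,5-triol (purchased) | Cc1c(O)cc(O)cc1O
F3 | step 8 | 1-(2,4,6-trihydroxy-3-methylphenyl)butan-1-one | CCCC(=O)c1c(O)cc(O)c(C)c1O
F4 | step 8 | 1-(2,6-dihydroxy-4-methoxy-3-methylphenyl)butan-1-one | CCCC(=O)c1c(O)cc(OC)c(C)c1O
F5 | step 8 | 1-{3-[(dimethylamino)methyl]-2,6-dihydroxy-4-methoxy-5-methylphenyl}butan-1-one | CCCC(=O)c1c(O)c(CN(C)C)c(OC)c(C)c1O
F6 | step 10 | 1-[2,4,6-tris(benzyloxy)-3,5-bis{[2-(benzyloxy)-3-butanoyl-4-hydroxy-6-methoxy-5-methylphenyl]methyl}phenyl]butan-1-one | CCCC(=O)c1c(OCc2ccccc2)c(Cc2c(OCc3ccccc3)c(C(=O)CCC)c(O)c(C)c2OC)c(OCc2ccccc2)c(Cc2c(OCc3ccccc3)c(C(=O)CCC)c(O)c(C)c2OC)c1OCc1ccccc1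
F7 | step 7 | 1-(propan-2-yloxy)hex-1-yn-3-one | CCCC(=O)C#COC(C)C
F8 | step 7 | 1,3,5-tris(benzyloxy)-2,4-bis{[3-butanoyl-4-hydroxy-6-methoxy-5-methyl-2-(propan-2-yloxy)phenyl]methyl}benzene | O(Cc1ccccc1)c1cc(OCc2ccccc2)c(Cc2c(OC(C)C)c(C(=O)CCC)c(O)c(C)c2OC)c(OCc2ccccc2)c1Cc1c(OC(C)C)c(C(=O)CCC)c(O)c(C)c1OC
F9 | step 3 | dimethyl (2E,2'E)-3,3'-[2,4,6-tris(benzyloxy)-1,3-phenylene]bis(prop-2-enoate) | COC(=O)/C=C/c1c(OCc2ccccc2)cc(OCc2ccccc2)c(/C=C/C(=O)OC)c1OCc1ccccc1
F10 | step 3 | dimethyl 3,3'-[2,4,6-tris(benzyloxy)-1,3-phenylene]dipropanoate | COC(=O)CCc1c(OCc2ccccc2)cc(OCc2ccccc2)c(CCC(=O)OC)c1OCc1ccccc1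
F11 | step 4 | methyl propanoate (purchased) | CCC(=O)OC
F12 | step 4 | lithium 1-methoxyprop-1-en-1-olate (geometry immaterial) | CC=C(OC)[O-].[Li+]
A1 | alternative 1 | 1-[3,5-bis{[2,4-bis(benzyloxy)-3-butanoyl-6-methoxy-5-methylphenyl]methyl}-2,4,6-trihydroxyphenyl]butan-1-one | CCCC(=O)c1c(O)c(Cc2c(OCc3ccccc3)c(C(=O)CCC)c(OCc3ccccc3)c(C)c2OC)c(O)c(Cc2c(OCc3ccccc3)c(C(=O)CCC)c(OCc3ccccc3)c(C)c2OC)c1O
A2 | alternative 1 | methyl 2,4-bis{[2,4-bis(benzyloxy)-3-butanoyl-6-methoxy-5-methylphenyl]methyl}-3,5,7-trioxodecanoate | COC(=O)C(Cc1c(OCc2ccccc2)c(C(=O)CCC)c(OCc2ccccc2)c(C)c1OC)C(=O)C(Cc1c(OCc2ccccc2)c(C(=O)CCC)c(OCc2ccccc2)c(C)c1OC)C(=O)CC(=O)CCC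
A3 | alternative 2 | 1-[4,6-bis(benzyloxy)-3,5-bis{[2,4-bis(benzyloxy)-3-butanoyl-6-methoxy-5-methylphenyl]methyl}-2-hydroxyphenyl]butan-1-one | CCCC(=O)c1c(O)c(Cc2c(OCc3ccccc3)c(C(=O)CCC)c(OCc3ccccc3)c(C)c2OC)c(OCc2ccccc2)c(Cc2c(OCc3ccccc3)c(C(=O)CCC)c(OCc3ccccc3)c(C)c2OC)c1OCc1ccccc1
A4 | alternative 2 | 3,5-bis(benzyloxy)-2,4-bis{[2,4-bis(benzyloxy)-3-butanoyl-6-methoxy-5-methylphenyl]methyl}-6-(trimethylsilyl)phenyl trifluoromethanesulfonate | C[Si](C)(C)c1c(OS(=O)(=O)C(F)(F)F)c(Cc2c(OCc3ccccc3)c(C(=O)CCC)c(OCc3ccccc3)c(C)c2OC)c(OCc2ccccc2)c(Cc2c(OCc3ccccc3)c(C(=O)CCC)c(OCc3ccccc3)c(C)c2OC)c1OCc1ccccc1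
A5 | alternative 2 | butanoic acid | CCCC(=O)O
A6 | alternative 3 | 1-[2,4,6-tris(benzyloxy)-3,5-bis[(3-butanoyl-2,4,6-trihydroxy-5-methylphenyl)methyl]phenyl]butan-1-one | CCCC(=O)c1c(OCc2ccccc2)c(Cc2c(O)c(C(=O)CCC)c(O)c(C)c2O)c(OCc2ccccc2)c(Cc2c(O)c(C(=O)CCC)c(O)c(C)c2O)c1OCc1ccccc1
A7 | alternative 3 | dimethyl 2,2'-{[2,4,6-tris(benzyloxy)-5-butanoyl-1,3-phenylene]bis(methylene)}bis(4-methyl-3,5,7-trioxodecanoate) | CCCC(=O)c1c(OCc2ccccc2)c(CC(C(=O)OC)C(=O)C(C)C(=O)CC(=O)CCC)c(OCc2ccccc2)c(CC(C(=O)OC)C(=O)C(C)C(=O)CC(=O)CCC)c1OCc1ccccc1
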